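**Retrosynthetic overview**
1. Target 33 ← Negishi coupling (C12–C13) of the alkylzinc from iodide 27 with (Z)-β-iodoenoate 31; 27 ← opening of δ-lactone 24, a temporary ring that ties C17 to the C12 oxygen.
2. 24 (C6=C7, C8–H) ← alkene-transposing reduction of the tosylhydrazone of enone 20 (C6 ketone, C7=C8).
3. 20 ← acyclic diketone 17 in one amine-catalysed Michael–aldol condensation [3+3]: C5–C10 closes ring A first, C7–C8 closes ring B second.
4. 17 ← mesityl oxide (C4–C7 and the gem-dimethyl), allyltrimethylsilane (C1–C3), 3-butyn-1-ol (C9–C12), MeMgBr (C20), dimethyl oxalate (C8, C17).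
5. Enabling feature: in ring B the ester-bearing C8 is allylic to C6=C7. This C6=C7–C8(H)–CO2Me array is the reduced, 1,3-transposed form of a 6-oxo-7-ene whose C7=C8 is an aldol-condensation alkene between a methyl ketone (C6, C7) and an α-keto ester (C8, C17). The quaternary C10 is β to that C8 carbonyl, so ring B (C5 to C10) splits into an acetonyl unit C5–C6–C7 and a 2-oxo-3-enoate unit C8–C9–C10.

Key step: step 9

Remark: locants C1–C20 are the labdane locants of the target (C4 gem-dimethyl, C10 methyl, C17 ester carbon on C8, side chain C11–C16); the target belongs to the ent-labdane series.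
Assumption: the sense of induction of the cinchona-derived primary amine in step 9 cannot be predicted with certainty; the pseudo-enantiomer, quinidine- or quinine-derived, that delivers 20 is fixed in a first screen, and the route is written for it.

**Route**

Step 1
Reactants: 1 mesityl oxide (4-methylpent-3-en-2-one); 2 allyltrimethylsilane
Product: 3 4,4-dimethylhept-6-en-2-one
Conditions: TiCl4 (1.0 equiv), CH2Cl2, −78 to −30 °C; H2O
Reagents that add atoms: none
Why: Hosomi–Sakurai conjugate allylation, in which the TiCl4-activated enone is attacked at its β-carbon by the γ-carbon of the allylsilane, builds the quaternary gem-dimethyl carbon C4 and leaves the methyl ketone (C6, C7); no stereocenter is formed.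

Step 2
Reactants: 3 4,4-dimethylhept-6-en-2-one; 4 ethylene glycol
Product: 5 2-(2,2-dimethylpent-4-en-1-yl)-2-methyl-1,3-dioxolane
Conditions: p-TsOH·H2O (cat.), benzene, reflux, Dean–Stark trap
Reagents that add atoms: none
Why: Acid-catalysed ketalization with azeotropic removal of water protects the methyl ketone against the organometallic reagents of steps 5 to 7.

Step 3
Reactants: 5 2-(2,2-dimethylpent-4-en-1-yl)-2-methyl-1,3-dioxolane
Product: 6 4,4-dimethyl-5-(2-methyl-1,3-dioxolan-2-yl)pentan-1-ol
Conditions: 9-BBN, THF, 0 °C to rt; then 3 M NaOH, 30% H2O2, 0 °C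
Reagents that add atoms: hydrogen peroxide, OO
Why: Anti-Markovnikov hydroboration of the terminal alkene with 9-BBN followed by basic oxidation should give the primary alcohol, the dioxolane being stable to base.

Step 4
Reactants: 6 4,4-dimethyl-5-(2-methyl-1,3-dioxolan-2-yl)pentan-1-ol
Product: 7 2-(5-iodo-2,2-dimethylpentyl)-2-methyl-1,3-dioxolane
Conditions: I2, PPh3, imidazole, CH2Cl2, 0 °C to rt
Reagents that add atoms: iodine, II
Why: Appel-type iodination of the unhindered primary alcohol proceeds by SN2 displacement of the oxyphosphonium ion, and imidazole keeps the medium buffered for the ketal.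

Step 5
Reactants: 7 2-(5-iodo-2,2-dimethylpentyl)-2-methyl-1,3-dioxolane; 8 3-butyn-1-ol
Product: 9 8,8-dimethyl-9-(2-methyl-1,3-dioxolan-2-yl)non-3-yn-1-ol
Conditions: 8 (1.5 equiv), n-BuLi (3.0 equiv), THF/DMPU, −78 to 0 °C; then 7, 0 °C to rt
Reagents that add atoms: none
Why: Acetylide alkylation, in which the dilithio derivative of 3-butyn-1-ol reacts with the primary iodide at the more nucleophilic acetylide carbon (SN2), joins C1 to C10.

Step 6
Reactants: 9 8,8-dimethyl-9-(2-methyl-1,3-dioxolan-2-yl)non-3-yn-1-ol; 10 methylmagnesium bromide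
Product: 12 (E)-3-iodo-4,8,8-trimethyl-9-(2-methyl-1,3-dioxolan-2-yl)non-3-en-1-ol (iodine and the new methyl cis), via alkenylmagnesium bromide 11 (not isolated)
Conditions: MeMgBr (5 equiv), Fe(acac)3 (0.2 equiv), THF, −78 to 0 °C; then I2 (6 equiv), THF, −78 °C to rt; aq Na2S2O3
Reagents that add atoms: iodine, II
Why: Alkoxide-directed iron-catalysed syn-carbomagnesiation of the homopropargylic alcohol delivers the methyl group (C20) to the alkyne carbon remote from oxygen and magnesium to the near one, and iodinolysis with retention fixes the tetrasubstituted alkene geometry.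

Step 7
Reactants: 12 (E)-3-iodo-4,8,8-trimethyl-9-(2-methyl-1,3-dioxolan-2-yl)non-3-en-1-ol; 13 dimethyl oxalate
Product: 16 (4E)-4-[6,6-dimethyl-7-(2-methyl-1,3-dioxolan-2-yl)heptan-2-ylidene]dihydro-2H-pyran-2,3(4H)-dione, via dilithio species 14 (not isolated), via lithium alkoxide keto ester 15 (not isolated)
Conditions: t-BuLi (3.1 equiv), Et2O, −78 °C; cannulate into 13 (2 equiv), THF, −78 to 0 °C; AcOH
Reagents that add atoms: none
Why: Iodine–lithium exchange with retention and C-acylation of the alkenyllithium by the oxalate give the α-keto ester (C8, C17), whose neighbouring lithium alkoxide should close the six-membered lactone by transesterification.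

Step 8
Reactants: 16 (4E)-4-[6,6-dimethyl-7-(2-methyl-1,3-dioxolan-2-yl)heptan-2-ylidene]dihydro-2H-pyran-2,3(4H)-dione
Product: 17 (4E)-4-(6,6-dimethyl-8-oxononan-2-ylidene)dihydro-2H-pyran-2,3(4H)-dione
Conditions: 1 M HCl, THF, 0 °C to rt
Reagents that add atoms: water, O
Why: Mild acid hydrolysis of the dioxolane releases the methyl ketone, the keto lactone carrying no other acid-labile group.

Step 9
Reactants: 17 (4E)-4-(6,6-dimethyl-8-oxononan-2-ylidene)dihydro-2H-pyran-2,3(4H)-dione
Product: 20 6-oxo-13,14,15,16-tetranor-ent-labd-7-en-17,12-olide (5-H anti and C11 syn to the 10-methyl), via Michael adduct 18 (not isolated), via aldol adduct 19 (not isolated)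
Conditions: 9-amino(9-deoxy)epi-quinidine or 9-amino(9-deoxy)epi-quinine (20 mol %, the pseudo-enantiomer giving 20), CF3CO2H (40 mol %), toluene, 40 °C, then 70 °C
Reagents that add atoms: none
Why: Proposed new method: the primary ammonium salt condenses with the methyl ketone, and its more substituted enamine (C5=C6) adds 6-exo-trig to C10 of the planar, s-cis-locked alkylidene keto lactone (Michael step, ring A); the adduct is drained as the stabilised enol of the cyclic 1,2-dicarbonyl, after which the C7 enamine attacks the C8 ketone (6-enolexo-exo-trig aldol, ring B) and the tertiary β-hydroxy ketone dehydrates to the doubly conjugated enone. The closest known reaction type is the amine-catalysed Michael–aldol [3+3] annulation of ketones with β,γ-unsaturated α-keto esters (a Robinson-type annulation), run here intramolecularly and onto a fully substituted β-carbon, which is why it is proposed and not assumed. C10 is set by the catalyst, which shields one face of the acceptor alkene whose geometry was fixed in step 6; C5 (α to the C6 ketone) and C9 (α to the C8 ketone before the aldol step, γ to the enone after it) stay epimerisable and should settle in the trans-fused decalin with C11 pseudo-equatorial, the arrangement in which the lactone is unstrained. Regioselectivity (C5 and not C7 in the Michael step, C7 and not C5 in the aldol step) is secured by ring size, because the wrong pairings need four-, eight- or ten-membered rings. The step also needs the amine to act at C6 in the presence of the keto lactone, which holding the amine as its salt and the steric bulk of the catalyst are meant to secure.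

Step 10
Reactants: 20 6-oxo-13,14,15,16-tetranor-ent-labd-7-en-17,12-olide; 21 p-toluenesulfonyl hydrazide
Product: 22 C6 tosylhydrazone of 20 (C=N geometry not defined)
Conditions: TsNHNH2 (1.3 equiv), PPTS (10 mol %), THF, 50 °C
Reagents that add atoms: none
Why: Acid-catalysed condensation at the only ketone gives the α,β-unsaturated tosylhydrazone, and cyclization to a pyridazinone is excluded because C6 and C17 are trans across C7=C8.

Step 11
Reactants: 22 C6 tosylhydrazone of 20
Product: 24 13,14,15,16-tetranor-ent-labd-6-en-17,12-olide (8-H syn to the 10-methyl, trans-fused lactone), via allylic diazene 23 (not isolated)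
Conditions: catecholborane (2.5 equiv), CHCl3, 0 °C; then NaOAc·3H2O (5 equiv), 60 °C
Reagents that add atoms: none
Why: In this alkene-transposing Caglioti-type reduction catecholborane delivers hydride 1,2 to C6 on the face away from the axial C4 and C10 methyls, sulfinate loss gives the allylic diazene with nitrogen syn to the 10-methyl, and its suprafacial retro-ene 1,5-hydrogen shift with loss of N2 places hydrogen on C8 on that same face while moving the alkene to C6=C7.

Step 12
Reactants: 24 13,14,15,16-tetranor-ent-labd-6-en-17,12-olide; 25 methanol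
Product: 26 methyl 12-hydroxy-13,14,15,16-tetranor-ent-labd-6-en-17-oate
Conditions: MeOH (solvent), p-TsOH·H2O (5 mol %), rt; solid NaHCO3, concentrate cold
Reagents that add atoms: none
Why: Acid-catalysed transesterification in methanol opens the δ-lactone to the methyl ester and the free C12 alcohol, and the absence of base keeps the allylic, ester-bearing C8 from epimerising or the alkene from moving into conjugation.

Step 13
Reactants: 26 methyl 12-hydroxy-13,14,15,16-tetranor-ent-labd-6-en-17-oate
Product: 27 methyl 12-iodo-13,14,15,16-tetranor-ent-labd-6-en-17-oate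
Conditions: I2, PPh3, imidazole, CH2Cl2, 0 °C
Reagents that add atoms: iodine, II
Why: Appel-type iodination of the primary alcohol under buffered, non-basic conditions, run directly on the crude hydroxy ester so that it outpaces relactonization.

Step 14
Reactants: 28 methyl 4-hydroxybut-2-ynoate; 29 acetic anhydride
Product: 30 methyl 4-acetoxybut-2-ynoate
Conditions: Ac2O (1.5 equiv), Sc(OTf)3 (1 mol %), MeCN, 0 °C
Reagents that add atoms: none
Why: Lewis-acid-catalysed O-acetylation avoids nucleophilic amine catalysts, which would add to the ynoate.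

Step 15
Reactants: 30 methyl 4-acetoxybut-2-ynoate
Product: 31 methyl (Z)-4-acetoxy-3-iodobut-2-enoate
Conditions: NaI (2 equiv), AcOH, 70 °C
Reagents that add atoms: sodium iodide, [Na+].[I-]
Why: Hydroiodination of the ynoate (conjugate addition of iodide, then anti protonation) should give the (Z)-β-iodoenoate with iodine cis to the ester and the acetoxymethyl group trans to it.

Step 16
Reactants: 27 methyl 12-iodo-13,14,15,16-tetranor-ent-labd-6-en-17-oate; 31 methyl (Z)-4-acetoxy-3-iodobut-2-enoate
Product: 33 dimethyl (13E)-16-acetoxy-ent-labda-6,13-diene-15,17-dioate (5R,8S,9R,10S), via alkylzinc iodide 32 (not isolated)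
Conditions: Zn dust (activated with Me3SiCl and 1,2-dibromoethane), DMA, 40 °C; then 31, Pd(PPh3)4 (5 mol %), THF, rt
Reagents that add atoms: none
Why: Zinc insertion into the primary iodide and Negishi coupling with the alkenyl iodide proceed with retention of alkene geometry (C12 cis to the ester, hence 13E) under neutral conditions that leave the C8 stereocenter, both esters and the acetate untouched.

**Compound list**
1 | mesityl oxide (4-methylpent-3-en-2-one) | CC(C)=CC(C)=O | starting material
2 | allyltrimethylsilane | C=CC[Si](C)(C)C | starting material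
3 | 4,4-dimethylhept-6-en-2-one | C=CCC(C)(C)CC(C)=O | intermediate
4 | ethylene glycol | OCCO | starting material
5 | 2-(2,2-dimethylpent-4-en-1-yl)-2-methyl-1,3-dioxolane | C=CCC(C)(C)CC1(C)OCCO1 | intermediate
6 | 4,4-dimethyl-5-(2-methyl-1,3-dioxolan-2-yl)pentan-1-ol | OCCCC(C)(C)CC1(C)OCCO1 | intermediate
7 | 2-(5-iodo-2,2-dimethylpentyl)-2-methyl-1,3-dioxolane | ICCCC(C)(C)CC1(C)OCCO1 | intermediate
8 | 3-butyn-1-ol | C#CCCO | starting material
9 | 8,8-dimethyl-9-(2-methyl-1,3-dioxolan-2-yl)non-3-yn-1-ol | OCCC#CCCCC(C)(C)CC1(C)OCCO1 | intermediate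
10 | methylmagnesium bromide | C[Mg]Br | starting material
11 | alkenylmagnesium bromide, bromomagnesium alkoxide of the carbomagnesiated 9 (magnesium and the new methyl cis) | CC1(CC(C)(C)CCC/C(C)=C(/[Mg]Br)CCO[Mg]Br)OCCO1 | intermediate (not isolated)
12 | (E)-3-iodo-4,8,8-trimethyl-9-(2-methyl-1,3-dioxolan-2-yl)non-3-en-1-ol | CC1(CC(C)(C)CCC/C(C)=C(/I)CCO)OCCO1 | intermediate
13 | dimethyl oxalate | COC(=O)C(=O)OC | starting material
14 | dilithio species, lithium alkoxide of the 3-lithio alkenol (lithium in place of iodine, same geometry as 12) | CC1(CC(C)(C)CCC/C(C)=C(/[Li])CCO[Li])OCCO1 | intermediate (not isolated)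
15 | lithium alkoxide of methyl (E)-3-(2-hydroxyethyl)-4,8,8-trimethyl-9-(2-methyl-1,3-dioxolan-2-yl)-2-oxonon-3-enoate | CC1(CC(C)(C)CCC/C(C)=C(/C(=O)C(=O)OC)CCO[Li])OCCO1 | intermediate (not isolated)
16 | (4E)-4-[6,6-dimethyl-7-(2-methyl-1,3-dioxolan-2-yl)heptan-2-ylidene]dihydro-2H-pyran-2,3(4H)-dione | CC1(CC(C)(C)CCC/C(C)=C2\CCOC(=O)C2=O)OCCO1 | intermediate
17 | (4E)-4-(6,6-dimethyl-8-oxononan-2-ylidene)dihydro-2H-pyran-2,3(4H)-dione | CC(=O)CC(C)(C)CCC/C(C)=C1\CCOC(=O)C1=O | intermediate
18 | Michael adduct, 4-(2-acetyl-1,3,3-trimethylcyclohexyl)dihydro-2H-pyran-2,3(4H)-dione (acetyl trans to the pyrandione ring and cis to the ring methyl on the quaternary carbon; in equilibrium with its C8 enol) | CC(=O)[C@@H]1C(C)(C)CCC[C@@]1(C)[C@@H]2CCOC(=O)C2=O | intermediate (not isolated)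
19 | aldol adduct, 8-hydroxy-6-oxo-13,14,15,16-tetranor-ent-labdan-17,12-olide (C8 configuration not defined) | O=C1OCC[C@@H]2C1(O)CC(=O)[C@@H]3C(C)(C)CCC[C@@]23C | intermediate (not isolated)
20 | 6-oxo-13,14,15,16-tetranor-ent-labd-7-en-17,12-olide (trans-fused decalin, C11 syn to the 10-methyl) | O=C1OCC[C@@H]2C1=CC(=O)[C@@H]3C(C)(C)CCC[C@@]23C | intermediate
21 | p-toluenesulfonyl hydrazide | Cc1ccc(cc1)S(=O)(=O)NN | starting material
22 | C6 tosylhydrazone of 20 | O=C1OCC[C@@H]2C1=CC(=NNS(=O)(=O)c4ccc(C)cc4)[C@@H]3C(C)(C)CCC[C@@]23C | intermediate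
23 | allylic diazene, 6-diazenyl-13,14,15,16-tetranor-ent-labd-7-en-17,12-olide (nitrogen syn to the 10-methyl) | O=C1OCC[C@@H]2C1=C[C@H](N=N)[C@@H]3C(C)(C)CCC[C@@]23C | intermediate (not isolated)
24 | 13,14,15,16-tetranor-ent-labd-6-en-17,12-olide (8-H syn to the 10-methyl, trans-fused lactone) | O=C1OCC[C@@H]2[C@@H]1C=C[C@@H]3C(C)(C)CCC[C@@]23C | intermediate
25 | methanol | CO | starting material
26 | methyl 12-hydroxy-13,14,15,16-tetranor-ent-labd-6-en-17-oate | OCC[C@@H]1[C@@H](C(=O)OC)C=C[C@@H]2C(C)(C)CCC[C@@]12C | intermediate
27 | methyl 12-iodo-13,14,15,16-tetranor-ent-labd-6-en-17-oate | ICC[C@@H]1[C@@H](C(=O)OC)C=C[C@@H]2C(C)(C)CCC[C@@]12C | intermediate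
28 | methyl 4-hydroxybut-2-ynoate | COC(=O)C#CCO | starting material
29 | acetic anhydride | CC(=O)OC(C)=O | starting material
30 | methyl 4-acetoxybut-2-ynoate | COC(=O)C#CCOC(C)=O | intermediate
31 | methyl (Z)-4-acetoxy-3-iodobut-2-enoate | COC(=O)/C=C(\I)COC(C)=O | intermediate
32 | alkylzinc iodide from 27 (iodozinc at C12) | I[Zn]CC[C@@H]1[C@@H](C(=O)OC)C=C[C@@H]2C(C)(C)CCC[C@@]12C | intermediate (not isolated)
33 | dimethyl (13E)-16-acetoxy-ent-labda-6,13-diene-15,17-dioate (5R,8S,9R,10S) | COC(=O)/C=C(\CC[C@@H]1[C@@H](C(=O)OC)C=C[C@@H]2C(C)(C)CCC[C@@]12C)COC(C)=O | target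

**Step count and risks**
Total steps: 16. Longest linear sequence: 14 (steps 1 to 13, then step 16).

Most likely to fail:

1. Step 9 (proposed new method). The conjugate addition at the fully substituted C10 may be slow or reversible, the catalyst may discriminate the two faces poorly, the amine may be consumed by the keto lactone, or the ring fusion may not equilibrate to trans. The fallback separates the two bond formations and uses a Lewis acid instead of an amine. It sets out from 17, which is converted with Me3SiI and (Me3Si)2NH into its more substituted (Z)-trimethylsilyl enol ether F1. Under Cu(OTf)2 and (S,S)-tert-butyl-bis(oxazoline), which chelate the 1,2-dicarbonyl of the keto lactone, F1 should close ring A by an enantioselective Mukaiyama–Michael addition to give Michael adduct 18. p-TsOH in hot toluene then effects the aldol condensation, and the sequence comes back to the route at 20.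

2. Step 10 (and with it step 11). Hydrazone formation at the C6 carbonyl, which is flanked by C5 and crowded by the C4 and C10 methyls, may be too slow, or hydride may add in the conjugate sense. The fallback sets out from 20. Conjugate reduction with [(Ph3P)CuH]6, followed by equilibration of C8 with DBU, should give the saturated keto lactone F2 with the trans-fused lactone. Kinetic deprotonation toward C7 with KHMDS and trapping with N-(5-chloro-2-pyridyl)triflimide gives the C6 enol triflate F3. Reduction with Pd(OAc)2, PPh3, HCO2H and Et3N then returns to the route at 24.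

3. Step 7. Attack of tert-butyllithium or of the alkoxide on the oxalate may compete with iodine–lithium exchange and C-acylation and lead to oligomeric acylation. The fallback sets out from 12, whose hydroxyl is acylated with methyl chlorooxoacetate and pyridine to the mixed methyl oxalate F4. A Parham-type cyclization (t-BuLi, THF, −100 °C), in which the alkenyllithium attacks the methyl ester carbonyl through a six-membered transition state, then returns to the route at 16.

Further compounds
F1 | step 9 | (Z)-trimethylsilyl enol ether of 17 at C5=C6 | C/C(O[Si](C)(C)C)=C/C(C)(C)CCC/C(C)=C1\CCOC(=O)C1=O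
F2 | step 10 | 6-oxo-13,14,15,16-tetranor-ent-labdan-17,12-olide (8-H syn to the 10-methyl) | O=C1OCC[C@@H]2[C@@H]1CC(=O)[C@@H]3C(C)(C)CCC[C@@]23C
F3 | step 10 | C6 enol triflate, 6-(trifluoromethylsulfonyloxy)-13,14,15,16-tetranor-ent-labd-6-en-17,12-olide | O=C1OCC[C@@H]2[C@@H]1C=C(OS(=O)(=O)C(F)(F)F)[C@@H]3C(C)(C)CCC[C@@]23C
F4 | step 7 | mixed methyl oxalate of 12 | COC(=O)C(=O)OCC/C(I)=C(/C)CCCC(C)(C)CC1(C)OCCO1
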